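The target and the trapped intermediate are both made from intermediate A, the first by a step of constant 0.0030 s⁻¹, the second by a step of constant 0.28 L mol⁻¹ s⁻¹ with the capture agent. The level of intermediate A therefore cancels from the ratio of their rates.

| setting | larch | ash | alder | oak |
|---|---|---|---|---|
| substrate | 0.17 M (fed, over 7.50 s) | 0.17 M | 0.17 M | 0.17 M |
| reagent | 0.900 equiv | 0.900 equiv | 0.900 equiv (fed, over 7.50 s) | 0.900 equiv |
| capture agent | 3.40 mM | 3.40 mM | 3.40 mM | 3.40 mM |
| time | 15 s |  | 15 s | 15 s |
| remark | all but substrate at the start; substrate goes in evenly over 7.50 s, the run ends at 15 s | a single well-mixed tank run continuously and read at steady state, 15 s in it on average | all but reagent at the start; reagent goes in evenly over 7.50 s, the run ends at 15 s | everything together in a closed stirred flask, run for 15 s |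

- the set-up with the highest share of target in all that became target or trapped intermediate, at the outlet or at the end ("none" if the first two lie within 2 percentage points) (larch / ash / alder / oak / none)
- share of target in all that became target or trapped intermediate, at the outlet or at the end, larch
- share of target in all that became target or trapped intermediate, at the outlet or at the end, ash
- share of target in all that became target or trapped intermediate, at the outlet or at the end, alder
- share of target in all that became target or trapped intermediate, at the outlet or at the end, oak

- the stated concentrations are those of everything mixed, before any reaction; amounts are the same in each set-up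
- the feed brings no volume worth counting
- run time (larch): 15 s

    intermediate A → target (k1 = 0.0030 s⁻¹)
    capture agent + intermediate A → trapped intermediate (k2 = 0.28 L mol⁻¹ s⁻¹)
    intermediate A ⇌ intermediate B (K3 = 1.6, k3 = 0.0058 s⁻¹)
    substrate + reagent ⇌ intermediate A (K4 = 1.2 L mol⁻¹, k4 = 4.9 L mol⁻¹ s⁻¹)

We fold the givens into one number. Φ = 3.15 is the target made per trapped intermediate while the capture agent stands at its charge; this selectivity factor reads as a share of 75.9%.

Is one number enough? That depends on how far the capture agent falls, so we count its turnovers, n: capture constant times intermediate A times time. The equilibrium of substrate and reagent, with nothing lost, puts intermediate A at 0.0229 M, so n = 0.0964. With intermediate A held at that level, a closed flask multiplies Φ by n over (one minus e^(−n)), giving 3.31 and, for oak, 76.8%. At the same level, the tank multiplies Φ by one plus n, so ash gets 77.6%. Larch and alder spend the first 7.50 s of 15 s building intermediate A, so we place them between Φ's share and oak. The spread of our estimates, from Φ's share up to ash, is 1.7 percentage points, less than the margin of 2 points, and we commit to no winner.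

The forecast, reasoning that “A sits at quasi-equilibrium with substrate and reagent”, gave larch 76.6%, ash 77.5%, alder 76.5%, oak 76.7%, and best: none. Against its oak and ash, our own reckoning stands at 76.8% and 77.6%.

The simulation gives larch 76.6%, ash 77.5%, alder 76.5%, oak 76.7%, and best: none.

Intermediate A has a half-life of 3.9 min by step 1 and, in oak, 12 min by step 2 at the charged capture agent, a ratio of 3.15, which is Φ = 3.15 again. Both are far longer than the 15 s run, and oak ends with 0.589% target and 0.178% trapped intermediate beside 85.1% substrate, each in percent of the substrate charged.

A neighbour of alder with 0.014 M capture agent has Φ = 0.765, a share of 43.4%. Its computed share is 44.2%.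

The constants used here come from no measurement; what happens was integrated by code.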